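**Retrosynthetic overview**
1. Target 11 ⇐ flavone 10 (5-OMe, 6'-O-iPr): one BCl3 operation frees both hydroxyls at the end.
2. Ring C (the pyranone) is the only ring formed, and it is closed last: 10 ⇐ 1,3-diketone 9 by cyclodehydration.
3. Key C3–C4 bond: 9 ⇐ salicylaldehyde 3 + β-keto sulfoxonium ylide 8. The formyl carbon of 3 reacts as a Rh-bound acyl nucleophile (acyl anion equivalent) and the ylide carbon of 8 as an electrophilic Rh-carbenoid (enolonium equivalent).
4. Rings A and B are the same aryl unit, so 3 and 8 both come from 3,4,5-trimethoxyphenol 1: 3 by formylation, 8 via isopropyl ether 4, ortho-lithiation/CO2 (acid 6) and acylation of the sulfoxonium methylide.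

Assumption: the target has no stereocentre (achiral), so there is no configuration to set; 3,4,5-trimethoxyphenol is taken as the commercial starting material.

**Route**

Step 1
Reactants: 1 3,4,5-trimethoxyphenol
Product: 3 6-hydroxy-2,3,4-trimethoxybenzaldehyde, via iminium chloride 2 (not isolated)
Conditions: POCl3 (1.5 equiv), DMF, 0 °C → rt; then H2O, 60 °C
Reagents that add atoms: N,N-dimethylformamide, CN(C)C=O; water, O
Why: Vilsmeier–Haack formylation; the only free ring positions (C2/C6, equivalent) are ortho to OH and ortho/para to OMe, so one regioisomer forms, and the iminium salt is hydrolysed on aqueous work-up.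

Step 2
Reactants: 1 3,4,5-trimethoxyphenol
Product: 4 5-isopropoxy-1,2,3-trimethoxybenzene
Conditions: 2-bromopropane, K2CO3, DMF, 60 °C
Reagents that add atoms: 2-bromopropane, CC(C)Br
Why: Williamson ether synthesis; the isopropyl ether survives BuLi and cationic Rh(III) and is later removed by the same BCl3 that cleaves the 5-OMe.

Step 3
Reactants: 4 5-isopropoxy-1,2,3-trimethoxybenzene
Product: 6 6-isopropoxy-2,3,4-trimethoxybenzoic acid, via aryllithium 5 (not isolated)
Conditions: n-BuLi, TMEDA, THF, 0 °C; CO2, −78 °C → rt; then 1 M HCl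
Reagents that add atoms: carbon dioxide, O=C=O
Why: Directed ortho-metalation; the only aryl C–H type lies between O-iPr and OMe (cooperative directing groups), and carboxylation of the aryllithium gives the acid.

Step 4
Reactants: 6 6-isopropoxy-2,3,4-trimethoxybenzoic acid
Product: 8 2-[dimethyl(oxo)-λ6-sulfanylidene]-1-(6-isopropoxy-2,3,4-trimethoxyphenyl)ethan-1-one, via acid chloride 7 (not isolated)
Conditions: (COCl)2, cat. DMF, CH2Cl2, 0 °C → rt; then Me3S(O)I/KOtBu (3 equiv, methylide preformed in THF at reflux), THF, 0 °C → rt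
Reagents that add atoms: trimethylsulfoxonium iodide, C[S+](C)(C)=O.[I-]
Why: C-acylation of dimethylsulfoxonium methylide (Corey–Chaykovsky reagent) by the acid chloride; a second equivalent of methylide deprotonates the acyl sulfoxonium salt to give the stabilised β-keto ylide.

Step 5 (key step)
Reactants: 3 6-hydroxy-2,3,4-trimethoxybenzaldehyde; 8 2-[dimethyl(oxo)-λ6-sulfanylidene]-1-(6-isopropoxy-2,3,4-trimethoxyphenyl)ethan-1-one
Product: 10 2-(6-isopropoxy-2,3,4-trimethoxyphenyl)-5,6,7-trimethoxy-4H-chromen-4-one, via 1,3-diketone 9 (not isolated)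
Conditions: [Cp*RhCl2]2 (4 mol %), AgSbF6 (16 mol %), NaOAc (30 mol %), PivOH (1 equiv), DCE, 100 °C; then TsOH·H2O, 100 °C
Reagents that add atoms: none
Why: Cp*Rh(III)-catalysed, phenol-directed aldehyde C–H activation followed by carbene migratory insertion (the salicylaldehyde/sulfoxonium ylide chromone annulation): the formyl carbon becomes a nucleophilic acyl–Rh (acyl anion equivalent) that migrates onto the electrophilic Rh-carbenoid formed from 8 with loss of DMSO — the reverse of the usual enolate-plus-acyl-electrophile pairing — then protodemetalation gives diketone 9 and acid closes the pyranone; both ortho positions of the ylide aryl are blocked, so ylide-directed arene C–H side reactions cannot occur, and no stereocentre is formed.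

Step 6
Reactants: 10 2-(6-isopropoxy-2,3,4-trimethoxyphenyl)-5,6,7-trimethoxy-4H-chromen-4-one
Product: 11 5-hydroxy-2-(6-hydroxy-2,3,4-trimethoxyphenyl)-6,7-dimethoxy-4H-chromen-4-one (5,6'-dihydroxy-6,7,2',3',4'-pentamethoxyflavone)
Conditions: BCl3 (5 equiv), CH2Cl2, −78 → 0 °C; then H2O
Reagents that add atoms: none
Why: Lewis-acid ether cleavage; the secondary isopropyl ether ionises readily and the 5-OMe is cleaved selectively through the six-membered boron chelate with the C4 carbonyl, while the non-chelated methyl ethers survive at ≤0 °C.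

**Compound list**
1 | 3,4,5-trimethoxyphenol | COc1cc(O)cc(OC)c1OC | starting material
2 | N-[(6-hydroxy-2,3,4-trimethoxyphenyl)methylidene]-N-methylmethanaminium chloride | C[N+](C)=Cc1c(O)cc(OC)c(OC)c1OC.[Cl-] | intermediate
3 | 6-hydroxy-2,3,4-trimethoxybenzaldehyde | O=Cc1c(O)cc(OC)c(OC)c1OC | intermediate
4 | 5-isopropoxy-1,2,3-trimethoxybenzene | CC(C)Oc1cc(OC)c(OC)c(OC)c1 | intermediate
5 | (6-isopropoxy-2,3,4-trimethoxyphenyl)lithium | [Li]c1c(OC(C)C)cc(OC)c(OC)c1OC | intermediate
6 | 6-isopropoxy-2,3,4-trimethoxybenzoic acid | OC(=O)c1c(OC(C)C)cc(OC)c(OC)c1OC | intermediate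
7 | 6-isopropoxy-2,3,4-trimethoxybenzoyl chloride | ClC(=O)c1c(OC(C)C)cc(OC)c(OC)c1OC | intermediate
8 | 2-[dimethyl(oxo)-λ6-sulfanylidene]-1-(6-isopropoxy-2,3,4-trimethoxyphenyl)ethan-1-one | CS(C)(=O)=CC(=O)c1c(OC(C)C)cc(OC)c(OC)c1OC | intermediate
9 | 1-(6-hydroxy-2,3,4-trimethoxyphenyl)-3-(6-isopropoxy-2,3,4-trimethoxyphenyl)propane-1,3-dione | COc1cc(O)c(C(=O)CC(=O)c2c(OC(C)C)cc(OC)c(OC)c2OC)c(OC)c1OC | intermediate
10 | 2-(6-isopropoxy-2,3,4-trimethoxyphenyl)-5,6,7-trimethoxy-4H-chromen-4-one | COc1cc(OC(C)C)c(-c2cc(=O)c3c(OC)c(OC)c(OC)cc3o2)c(OC)c1OC | intermediate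
11 | 5-hydroxy-2-(6-hydroxy-2,3,4-trimethoxyphenyl)-6,7-dimethoxy-4H-chromen-4-one | COc1cc(O)c(-c2cc(=O)c3c(O)c(OC)c(OC)cc3o2)c(OC)c1OC | target

**Step count**
Total: 6 steps. Longest linear sequence: 5 steps (1 → 4 → 6 → 8 → 10 → 11).

**Three steps most likely to fail**

Step 5 is the most exposed. Both partners are di-ortho-substituted and electron-rich, and O–H insertion of the carbenoid into the phenol (leading to a 2-aroylbenzofuran) or slow ring closure at the hindered ketone could erode the yield. The fallback sets out from 1 and 7 and comes back at 9. It gives up C–H activation for a carbanion acylation. Compound 1 is acetylated ortho to the hydroxyl (AcOH, BF3·OEt2, 90 °C) to give 1-(6-hydroxy-2,3,4-trimethoxyphenyl)ethan-1-one F1. Its phenoxide–enolate dianion (LiHMDS, 3 equiv, THF, −78 °C) is C-acylated with acid chloride 7, and acidic work-up gives the same diketone 9, which is closed to 10 with TsOH as in step 5.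

Step 6 can over-dealkylate (the 6-OMe next to the boron chelate, or the crowded 2'-/3'-OMe) or stop after loss of the isopropyl group. The fallback sets out from 10 and comes back at 11. It replaces the single global Lewis-acid step by two operations with different mechanisms. AlCl3 (1.5 equiv, CH2Cl2, 0 °C) removes only the secondary isopropyl group to give 2-(6-hydroxy-2,3,4-trimethoxyphenyl)-5,6,7-trimethoxy-4H-chromen-4-one F2; any 5-O-demethylation at this stage is already product-forming. Protic hydrolysis of the vinylogous-ester 5-OMe (conc. HCl/EtOH, reflux), which is specific for the methoxy peri to the protonated C4 carbonyl, then gives 11.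

Step 3 can suffer from incomplete metalation of the tetra-alkoxyarene or from attack of the aryllithium on the lithium carboxylate (diaryl ketone). The fallback sets out from 3 and comes back at 6. It avoids organolithium chemistry: 3 is O-alkylated (2-bromopropane, K2CO3, DMF, 60 °C) to 6-isopropoxy-2,3,4-trimethoxybenzaldehyde F3, which is oxidised to 6 by Pinnick oxidation (NaClO2, NaH2PO4, 2-methyl-2-butene, t-BuOH/H2O).

**Further compounds**
F1 | step 5 | 1-(6-hydroxy-2,3,4-trimethoxyphenyl)ethan-1-one | CC(=O)c1c(O)cc(OC)c(OC)c1OC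
F2 | step 6 | 2-(6-hydroxy-2,3,4-trimethoxyphenyl)-5,6,7-trimethoxy-4H-chromen-4-one | COc1cc(O)c(-c2cc(=O)c3c(OC)c(OC)c(OC)cc3o2)c(OC)c1OC
F3 | step 3 | 6-isopropoxy-2,3,4-trimethoxybenzaldehyde | CC(C)Oc1cc(OC)c(OC)c(OC)c1C=O
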